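**Strategy.** Everything rests on opening ring C (O1, C2, C3, C4, C4a, C8a; flavanone numbering) at C2–C3 and C4–C4a, so that the C3–C4 unit becomes a diazoacetyl group on the C2 carbinol carbon. In the key step light triggers a Wolff rearrangement of this α-aryloxy diazoketone: C2 migrates with retention from C4 to C3, and the ketene carbon C4 then acylates C4a, the only free position ortho to O1 on the electron-rich trioxygenated ring A (C8 carries the prenyl group), closing ring C. The precursor is an open-chain (R)-aryloxy(4-methoxyphenyl)acetyl diazomethane from (S)-4-methoxymandelic acid and 3,5-dimethoxy-2-prenylphenol; C2 is set beforehand by Mitsunobu inversion.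

Key step: step 6

Remark: the target is the (2S)-flavanone; (S)-4-methoxymandelic acid is taken as a commercial, enantiopure starting material.

**Step 1**
Reactants: 1 3,5-dimethoxyphenol
Product: 2 3,5-dimethoxy-2-(3-methylbut-2-en-1-yl)phenol
Conditions: NaH (1.0 equiv), PhMe, 0 °C; then prenyl bromide (1.0 equiv), 25 °C
Reagents that add atoms: 1-bromo-3-methylbut-2-ene (prenyl bromide), CC(C)=CCBr
Why: Ortho-selective C-allylation of a sodium phenoxide in a non-polar solvent: the contact ion pair delivers prenyl bromide to the ortho carbon by direct SN2 displacement (no allylic transposition), the two ortho positions of 1 are equivalent, and one equivalent of base and halide limits double alkylation.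

**Step 2**
Reactants: 3 (S)-4-methoxymandelic acid
Product: 4 methyl (S)-4-methoxymandelate
Conditions: MeI, KHCO3, DMF, 25 °C
Reagents that add atoms: iodomethane, CI
Why: O-Alkylation of the carboxylate (SN2 on MeI) under weakly basic conditions; the secondary benzylic hydroxyl is not alkylated and the stereocenter is not touched.

**Step 3**
Reactants: 2 3,5-dimethoxy-2-(3-methylbut-2-en-1-yl)phenol; 4 methyl (S)-4-methoxymandelate
Product: 5 methyl (2R)-2-[3,5-dimethoxy-2-(3-methylbut-2-en-1-yl)phenoxy]-2-(4-methoxyphenyl)acetate
Conditions: PPh3, DIAD, THF, 0 °C to 25 °C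
Reagents that add atoms: none
Why: Mitsunobu etherification: the phenol (pKa about 10) attacks the alkoxyphosphonium ion of 4 by SN2 with inversion, so the (S)-carbinol should give the (R)-aryl ether, the adjacent ester group disfavoring ionization of the anisyl carbinol carbon.

**Step 4**
Reactants: 5 methyl (2R)-2-[3,5-dimethoxy-2-(3-methylbut-2-en-1-yl)phenoxy]-2-(4-methoxyphenyl)acetate
Product: 6 (2R)-2-[3,5-dimethoxy-2-(3-methylbut-2-en-1-yl)phenoxy]-2-(4-methoxyphenyl)acetic acid
Conditions: LiOH·H2O (1.5 equiv), THF/H2O (3:1), 0 °C; then 1 M HCl to pH 3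
Reagents that add atoms: lithium hydroxide, [Li+].[OH-]
Why: Saponification of an unhindered methyl ester (BAc2) with a small excess of hydroxide at 0 °C, where ester cleavage should outrun enolization at the benzylic α-carbon, so that the configuration is kept.

**Step 5**
Reactants: 6 (2R)-2-[3,5-dimethoxy-2-(3-methylbut-2-en-1-yl)phenoxy]-2-(4-methoxyphenyl)acetic acid
Product: 8 (3R)-1-diazo-3-[3,5-dimethoxy-2-(3-methylbut-2-en-1-yl)phenoxy]-3-(4-methoxyphenyl)propan-2-one, via acid chloride 7 (not isolated)
Conditions: 1-chloro-N,N,2-trimethylprop-1-en-1-amine, CH2Cl2, 0 °C; then CH2N2 (3 equiv), Et2O, 0 °C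
Reagents that add atoms: diazomethane, C=[N+]=[N-]; 1-chloro-N,N,2-trimethylprop-1-en-1-amine, CC(C)=C(Cl)N(C)C (its chlorine stays only in 7)
Why: Acylation of diazomethane by an acid chloride formed under neutral conditions with the α-chloroenamine (first stage of an Arndt–Eistert sequence); no amine base is present, so 7 should neither epimerize nor eliminate to a ketene, and excess diazomethane removes the HCl as chloromethane before it can add to the prenyl double bond.

**Step 6**
Reactants: 8 (3R)-1-diazo-3-[3,5-dimethoxy-2-(3-methylbut-2-en-1-yl)phenoxy]-3-(4-methoxyphenyl)propan-2-one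
Product: 10 (2S)-5,7-dimethoxy-2-(4-methoxyphenyl)-8-(3-methylbut-2-en-1-yl)-2,3-dihydro-4H-chromen-4-one, via ketene 9 (not isolated)
Conditions: hν (405 nm LED), PhMe (0.01 M), 4 Å MS, 25 °C; then 60 °C
Reagents that add atoms: none
Why: Proposed new method: irradiation of the s-cis diazoketone should expel N2 with concerted 1,2-shift of the C2 carbinol carbon from C4 to C3 (Wolff rearrangement, forming C2–C3) to give the β-aryloxy ketene 9, whose sp carbon C4 is then attacked by C4a of the trioxygenated ring A (intramolecular electrophilic aromatic substitution, forming C4–C4a), and proton transfer in the arenium enolate gives the aryl ketone. The closest known reactions are the Wolff rearrangement of the Arndt–Eistert sequence, which carries a stereogenic migrating carbon over with retention, and Friedel–Crafts-type acylations of electron-rich arenes by ketenes generated in situ; the capture of a Wolff ketene by an arene without a promoter is the unproven part. Ring C closes in a 6-exo-dig mode, C4a attacking the sp carbon of the ketene while the C=O π bond stays outside the ring. No new stereocenter is formed: C2 comes from 8 with retention, and its descriptor changes from R to S only because the ranking of its substituents changes. The step needs migration over carbene C–H insertion into ring A (metal-free photolysis at a wavelength the product does not absorb should secure this), acylation at C4a only (C8 is blocked by the prenyl group and C4a is ortho or para to all three ring oxygens), and ring closure over ketene dimerization or hydration (high dilution, molecular sieves, no external nucleophile).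

**Step 7**
Reactants: 10 (2S)-5,7-dimethoxy-2-(4-methoxyphenyl)-8-(3-methylbut-2-en-1-yl)-2,3-dihydro-4H-chromen-4-one
Product: 11 flowerine, (2S)-5-hydroxy-7-methoxy-2-(4-methoxyphenyl)-8-(3-methylbut-2-en-1-yl)-2,3-dihydro-4H-chromen-4-one
Conditions: MgI2·OEt2, THF, 50 °C; then 1 M HCl
Reagents that add atoms: none
Why: Chelation-controlled aryl methyl ether cleavage: Mg2+ is held between the C4 carbonyl oxygen and the 5-methoxy oxygen and iodide removes that methyl group by SN2, so the 7- and 4'-methoxy groups, the prenyl group and C2 should stay untouched.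

**Compound list**
1 | 3,5-dimethoxyphenol | COc1cc(O)cc(OC)c1 | starting material
2 | 3,5-dimethoxy-2-(3-methylbut-2-en-1-yl)phenol | COc1cc(O)c(CC=C(C)C)c(OC)c1 | intermediate
3 | (S)-4-methoxymandelic acid | COc1ccc([C@H](O)C(=O)O)cc1 | starting material
4 | methyl (S)-4-methoxymandelate | COc1ccc([C@H](O)C(=O)OC)cc1 | intermediate
5 | methyl (2R)-2-[3,5-dimethoxy-2-(3-methylbut-2-en-1-yl)phenoxy]-2-(4-methoxyphenyl)acetate | COc1ccc([C@@H](Oc2cc(OC)cc(OC)c2CC=C(C)C)C(=O)OC)cc1 | intermediate
6 | (2R)-2-[3,5-dimethoxy-2-(3-methylbut-2-en-1-yl)phenoxy]-2-(4-methoxyphenyl)acetic acid | COc1ccc([C@@H](Oc2cc(OC)cc(OC)c2CC=C(C)C)C(=O)O)cc1 | intermediate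
7 | (2R)-2-[3,5-dimethoxy-2-(3-methylbut-2-en-1-yl)phenoxy]-2-(4-methoxyphenyl)acetyl chloride | COc1ccc([C@@H](Oc2cc(OC)cc(OC)c2CC=C(C)C)C(Cl)=O)cc1 | intermediate (not isolated)
8 | (3R)-1-diazo-3-[3,5-dimethoxy-2-(3-methylbut-2-en-1-yl)phenoxy]-3-(4-methoxyphenyl)propan-2-one | COc1ccc([C@@H](Oc2cc(OC)cc(OC)c2CC=C(C)C)C(=O)C=[N+]=[N-])cc1 | intermediate
9 | (3S)-3-[3,5-dimethoxy-2-(3-methylbut-2-en-1-yl)phenoxy]-3-(4-methoxyphenyl)prop-1-en-1-one (ketene) | COc1ccc([C@@H](Oc2cc(OC)cc(OC)c2CC=C(C)C)C=C=O)cc1 | intermediate (not isolated)
10 | (2S)-5,7-dimethoxy-2-(4-methoxyphenyl)-8-(3-methylbut-2-en-1-yl)-2,3-dihydro-4H-chromen-4-one | COc1ccc([C@@H]2CC(=O)c3c(OC)cc(OC)c(CC=C(C)C)c3O2)cc1 | intermediate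
11 | flowerine, (2S)-5-hydroxy-7-methoxy-2-(4-methoxyphenyl)-8-(3-methylbut-2-en-1-yl)-2,3-dihydro-4H-chromen-4-one | COc1ccc([C@@H]2CC(=O)c3c(O)cc(OC)c(CC=C(C)C)c3O2)cc1 | target

**Step count.** Total: 7 steps. Longest linear sequence: 6 steps (steps 1, 3, 4, 5, 6, 7).

**Steps most likely to fail**

Step 6 (proposed new method). The ketene may be consumed by dimerization or by traces of water before ring A attacks it, or the excited diazoketone may leak into carbene-type C–H insertion. The fallback sets out from diazoketone 8 and separates the two bond formations. A silver-catalyzed Wolff rearrangement in the presence of water (PhCO2Ag cat., Et3N, THF/H2O; Arndt–Eistert homologation with retention at C2) should give (3S)-3-[3,5-dimethoxy-2-(3-methylbut-2-en-1-yl)phenoxy]-3-(4-methoxyphenyl)propanoic acid F1. Neutral chlorination with 1-chloro-N,N,2-trimethylprop-1-en-1-amine in CH2Cl2 should give (3S)-3-[3,5-dimethoxy-2-(3-methylbut-2-en-1-yl)phenoxy]-3-(4-methoxyphenyl)propanoyl chloride F2. Intramolecular Friedel–Crafts acylation at C4a in 1,1,1,3,3,3-hexafluoropropan-2-ol at 25 °C, without a Lewis acid, then comes back to the route at 10.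

Step 3. Partial ionization of the activated anisyl carbinol may erode the enantiopurity, and substitution by the ortho-substituted phenol may be slow. The fallback sets out from phenol 2 and commercial methyl 4-methoxyphenylacetate and sets the stereocenter by catalyst control instead of inversion. Diazo transfer (4-acetamidobenzenesulfonyl azide, DBU, MeCN) should give methyl 2-diazo-2-(4-methoxyphenyl)acetate F3. An enantioselective carbene insertion into the O–H bond of 2 (PdCl2(PhCN)2, a chiral spirobiindane bisoxazoline ligand, NaB[3,5-(CF3)2C6H3]4, CHCl3, 25 °C; ligand enantiomer chosen for the R product) then comes back to the route at 5.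

Step 1. O-alkylation, alkylation at the para carbon and double alkylation may compete with the wanted ortho C-alkylation. The fallback sets out from 1 and delivers the prenyl group by a sigmatropic shift that can only reach an ortho carbon. Etherification with 3-chloro-3-methylbut-1-yne (K2CO3, KI, CuI cat., acetone) should give 1,3-dimethoxy-5-[(2-methylbut-3-yn-2-yl)oxy]benzene F4. Semi-hydrogenation (H2, Pd/CaCO3 poisoned with Pb(OAc)2, quinoline, EtOAc) should give 1,3-dimethoxy-5-[(2-methylbut-3-en-2-yl)oxy]benzene F5. An aromatic Claisen rearrangement (PhMe, 110 °C) onto either of the two equivalent ortho positions, with allyl inversion, then comes back to the route at 2.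

**Further compounds**
F1 | step 6 | (3S)-3-[3,5-dimethoxy-2-(3-methylbut-2-en-1-yl)phenoxy]-3-(4-methoxyphenyl)propanoic acid | COc1ccc([C@@H](Oc2cc(OC)cc(OC)c2CC=C(C)C)CC(=O)O)cc1
F2 | step 6 | (3S)-3-[3,5-dimethoxy-2-(3-methylbut-2-en-1-yl)phenoxy]-3-(4-methoxyphenyl)propanoyl chloride | COc1ccc([C@@H](Oc2cc(OC)cc(OC)c2CC=C(C)C)CC(Cl)=O)cc1
F3 | step 3 | methyl 2-diazo-2-(4-methoxyphenyl)acetate | COC(=O)C(=[N+]=[N-])c1ccc(OC)cc1
F4 | step 1 | 1,3-dimethoxy-5-[(2-methylbut-3-yn-2-yl)oxy]benzene | COc1cc(OC)cc(OC(C)(C)C#C)c1
F5 | step 1 | 1,3-dimethoxy-5-[(2-methylbut-3-en-2-yl)oxy]benzene | COc1cc(OC)cc(OC(C)(C)C=C)c1
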